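The constants were drawn at random within sensible limits; the run is a simulation.

- Reckon the dissolved gas first: at a held gas level the target step is pseudo-first-order in starting material, as the side step is first-order, so the ratio of the two rates follows from that one concentration.

solid substrate 0.020 M; gas phase 3.9 mM (held); protic impurity 2.00 mM; time 5.0 h

1. the target standing at 5.0 h, as a percentage of the solid substrate charged
2. the change that raises the amount of target at 5.0 h, in percent of the solid substrate charged most ("none" if none brings more than 2 percentage points) (theta / gamma / alpha / epsilon / none)
3. amount of target at 5.0 h, in percent of the solid substrate charged, after gamma

- as a solid, counted per litre of solution: solid substrate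
- at the start none of the gas is dissolved
- at the start none of the solid substrate is in solution
- run time (flask): 5.0 h

- theta: doubling the saturation concentration of gas phase, all else as stated
- gamma: doubling the solubility in step 6, all else as stated
- alpha: doubling the transfer coefficient of step 1, all else as stated
- epsilon: doubling the dissolution coefficient of step 6, all else as stated

- The break-even gas level, the dissolved gas at which target and side product form equally fast, is the side rate constant over the target rate constant, 2.04 mM; gas level over break-even level is the selectivity factor.
- The flask looks contradictory: its saturation concentration of 3.9 mM lies above break-even, and the gas feed could deliver 38.6% of the charge by 5.0 h, yet with the protic impurity at its charge I reckon dissolved gas at 0.622 mM, below it.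
- The two numbers fit together because the impurity, at its charge, removes gas with a half-life of 0.33 h, shorter than the 1.75 h of transfer.
- The full feed needs 1.30 h to consume the impurity; allowing double that for filling leaves a window of 2.41 h near break-even.
- In that window, I take starting material at the level where dissolution balances both equal losses, 2.70 mM, which makes 1.29 mM of target.
- Drift to the isomer over the mean age takes 20.4%, so my figure is 5.14%.
- Doubling the solubility doubles that level, giving me 10.3%. Doubling the saturation concentration widens the window to 3.70 h, longer, and raises the gas ceiling, so I choose it.
- The forecast gives 5.5%, 9.7% and theta, whose change “burns off the impurity in half the time and gives the biggest gain”; its first figure is above mine, its second below mine.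

    gas phase ⇌ dissolved gas, rate k1*(csat - [dissolved gas]) (k1 = 1.1 × 10⁻⁴ /s, csat = 3.9 mM)
    starting material + dissolved gas → target (k2 = 0.027 /M/s)
    starting material → side product (k3 = 5.5 × 10⁻⁵ /s)
    dissolved gas + protic impurity → quenched reagent (k4 = 0.29 /M/s)
    target ⇌ isomer of the product (K5 = 0.65, k5 = 4.7 × 10⁻⁵ /s)
    solid substrate ⇌ starting material, rate k6*(cs6 - [starting material]) while solid is left; crystals form when [starting material] > cs6 (cs6 = 12 mM, k6 = 3.2 × 10⁻⁵ /s)

- The flask gives 5.39%, 9.05% after the solubility change, and theta as the best change, at 5.3 percentage points. At 5.00 h the flask's starting material has a half-life of 3.5 h by the target step, and 3.5 h by the side step alone, with dissolved gas at 0.00206 M. In the flask, target plus isomer over side product is 0.693, which times break-even is a gas level of 1.41 mM averaged over the run with starting material as the weight. The neighbour flask, with 0.080 M of solid substrate, shows a ratio of 0.693, a weighted gas level of 1.41 mM.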